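**Plan**
1. Retrosynthetic cuts: the C6 veratrate ester; then the C5–H and C6–O bonds (back to a C5=C6 olefin); then C6–C7 and C1–C5 together in one intramolecular [5+2] cycloaddition; then C4–C(alkyne) and C2–C3 of the tether (alkynylation, aldol); last the three cyclopropane bonds (intramolecular cyclopropanation of an allylic diazoacetate).
2. Enabling feature: C7–C8(Me)=C9–C10–C1 of the seven-membered ring is the five-carbon unit of a vinylcyclopropane (three-membered ring C9–C10–C1, isopropenyl on C9, strained C9–C1 bond given up), and C5–C6 is an alkyne held on C1 by the C2–C3–C4 chain that becomes the five-membered ring.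
3. Forward order: cyclopropane carrying the C10 oxygen and the C1 quaternary centre, then the C2–C4 chain, then both carbocycles at once, then C5/C6, then the esters.
4. Stereochemistry: absolute configuration (C1, C10) from a chiral Rh carboxamidate cyclopropanation; C2 from a substrate-controlled boron aldol; C4 from a chelation-controlled alkynylation; C5 from hydroxyl-directed epoxidation and radical opening; C6 from hydroxyl-directed hydride delivery.

Key step: step 11

Numbering used below: daucane numbering (C1 quaternary ring-fusion carbon with the C15 methyl, C2–C4 in the five-membered ring, C5 ring-fusion CH, C6–C10 in the seven-membered ring); β is the face of the C15 methyl group, α the opposite face.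

**Route**

Step 1
Reactants: 1 2-methylidenepropane-1,3-diol; 2 4-methoxybenzaldehyde dimethyl acetal
Product: 3 2-(4-methoxyphenyl)-5-methylidene-1,3-dioxane
Conditions: PPTS (5 mol %), CH2Cl2, 4 Å MS, rt
Reagents that add atoms: none
Why: Acid-catalysed transacetalisation of a 1,3-diol with a dimethyl acetal gives the six-membered cyclic acetal, driven by removal of methanol; no stereocentre is formed.

Step 2
Reactants: 3 2-(4-methoxyphenyl)-5-methylidene-1,3-dioxane
Product: 4 2-(4-methoxyphenyl)-5-methyl-4H-1,3-dioxine (racemic at C2)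
Conditions: RuHCl(CO)(PPh3)3 (1 mol %), toluene, 80 °C
Reagents that add atoms: none
Why: Metal-hydride-catalysed isomerisation of an allyl ether to an enol ether moves the exocyclic double bond into the ring, where it is conjugated with oxygen; the ring holds the enol oxygen and the CH2O arm cis.

Step 3
Reactants: 4 2-(4-methoxyphenyl)-5-methyl-4H-1,3-dioxine
Product: 5 (Z)-3-[(4-methoxybenzyl)oxy]-2-methylprop-2-en-1-ol
Conditions: i-Bu2AlH (2.5 equiv), CH2Cl2, −78 → 0 °C; aq. potassium sodium tartrate
Reagents that add atoms: none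
Why: Reductive opening of a p-methoxybenzylidene acetal: aluminium should bind the more basic alkyl oxygen, so the bond from the acetal carbon to that oxygen breaks, hydride adds to the aryl-stabilised oxocarbenium ion, the PMB group stays on the enol oxygen and the Z geometry fixed by the ring is kept.

Step 4
Reactants: 5 (Z)-3-[(4-methoxybenzyl)oxy]-2-methylprop-2-en-1-ol; 6 glyoxylic acid chloride p-toluenesulfonylhydrazone
Product: 7 (Z)-3-[(4-methoxybenzyl)oxy]-2-methylprop-2-en-1-yl 2-diazoacetate
Conditions: 6 (1.8 equiv), PhNMe2, CH2Cl2, 0 °C; then Et3N, 0 °C → rt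
Reagents that add atoms: none
Why: O-Acylation by the acid chloride followed by base-induced loss of p-toluenesulfinate from the tosylhydrazone (Bamford–Stevens-type diazo formation) gives the diazoacetate under basic conditions that spare the enol ether.

Step 5
Reactants: 7 (Z)-3-[(4-methoxybenzyl)oxy]-2-methylprop-2-en-1-yl 2-diazoacetate
Product: 8 (1R,5R,6R)-6-[(4-methoxybenzyl)oxy]-5-methyl-3-oxabicyclo[3.1.0]hexan-2-one
Conditions: Rh2(MPPIM)4 (1 mol %, the antipode that gives the drawn configuration of 8; MPPIM = methyl 1-(3-phenylpropanoyl)-2-oxoimidazolidine-4-carboxylate), CH2Cl2, reflux, slow addition of 7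
Reagents that add atoms: none
Why: Intramolecular cyclopropanation of an allylic diazoacetate through a rhodium carbenoid: the lactone tether forces the carbonyl-bearing carbon and the CH2O-bearing carbon cis, the Z enol ether geometry is transferred so that the PMBO group is endo (cis to both), and the chiral carboxamidate ligands select the alkene face, which fixes the absolute configuration of the future C1 and C10.

Step 6
Reactants: 8 (1R,5R,6R)-6-[(4-methoxybenzyl)oxy]-5-methyl-3-oxabicyclo[3.1.0]hexan-2-one
Product: 9 1-[(1R,2R,3R)-3-(hydroxymethyl)-2-[(4-methoxybenzyl)oxy]-3-methylcyclopropyl]ethan-1-one (in equilibrium with its cyclic hemiketal)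
Conditions: MeLi (1.05 equiv), THF, −78 °C; AcOH, −78 °C
Reagents that add atoms: methyllithium, C[Li]
Why: Mono-addition of an organolithium to a lactone: the tetrahedral lithium alkoxide is stable at −78 °C and gives the methyl ketone (as hemiketal) on quenching; the cyclopropane stereocentres are not touched.

Step 7
Reactants: 9 1-[(1R,2R,3R)-3-(hydroxymethyl)-2-[(4-methoxybenzyl)oxy]-3-methylcyclopropyl]ethan-1-one
Product: 10 [(1R,2R,3R)-2-[(4-methoxybenzyl)oxy]-1-methyl-3-(prop-1-en-2-yl)cyclopropyl]methanol
Conditions: Ph3PCH3Br (3 equiv), KOt-Bu (2.8 equiv), THF, 0 °C → rt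
Reagents that add atoms: methyltriphenylphosphonium bromide, C[P+](c1ccccc1)(c1ccccc1)c1ccccc1.[Br-]
Why: Wittig methylenation of the methyl ketone, which is released from the hemiketal under the basic conditions, gives the isopropenyl group cis to the CH2OH arm without touching the stereocentres.

Step 8
Reactants: 10 [(1R,2R,3R)-2-[(4-methoxybenzyl)oxy]-1-methyl-3-(prop-1-en-2-yl)cyclopropyl]methanol
Product: 11 (1S,2R,3R)-2-[(4-methoxybenzyl)oxy]-1-methyl-3-(prop-1-en-2-yl)cyclopropane-1-carbaldehyde
Conditions: Dess–Martin periodinane (1.3 equiv), NaHCO3, CH2Cl2, 0 °C; used at once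
Reagents that add atoms: none
Why: Dess–Martin oxidation of a neopentyl-type primary alcohol under buffered conditions; the cis-alkenyl cyclopropane carbaldehyde is kept cold and used directly because it can undergo a [3,3] retro-Claisen shift to a dihydrooxepine on warming.

Step 9
Reactants: 11 (1S,2R,3R)-2-[(4-methoxybenzyl)oxy]-1-methyl-3-(prop-1-en-2-yl)cyclopropane-1-carbaldehyde; 12 3-methylbutan-2-one
Product: 15 (1S)-1-hydroxy-1-[(1R,2R,3R)-2-[(4-methoxybenzyl)oxy]-1-methyl-3-(prop-1-en-2-yl)cyclopropyl]-4-methylpentan-3-one, via boron enolate 13 (not isolated), via boron aldolate 14 (not isolated)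
Conditions: 12, (c-C6H11)2BCl, Et3N, Et2O, −78 → 0 °C; then 11, −78 → −20 °C; MeOH, pH 7 buffer, H2O2, 0 °C
Reagents that add atoms: none
Why: Boron-mediated aldol addition of a methyl ketone through a closed chair transition state without chelation: the aldehyde should react in the conformer with C=O eclipsing the ring methyl group and be attacked from the side of the ring carbon that carries the PMB ether, which is less shielded than the side carrying the cis isopropenyl group, and this sets C2.

Step 10
Reactants: 15 (1S)-1-hydroxy-1-[(1R,2R,3R)-2-[(4-methoxybenzyl)oxy]-1-methyl-3-(prop-1-en-2-yl)cyclopropyl]-4-methylpentan-3-one; 16 ethynylmagnesium bromide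
Product: 18 (3R,5S)-5-[(1R,2R,3R)-2-[(4-methoxybenzyl)oxy]-1-methyl-3-(prop-1-en-2-yl)cyclopropyl]-3-(propan-2-yl)pent-1-yne-3,5-diol, via magnesium alkoxide 17 (not isolated)
Conditions: HC≡CMgBr (4 equiv), THF/CH2Cl2, −78 → −30 °C; aq. NH4Cl
Reagents that add atoms: none
Why: Chelation-controlled 1,2-addition of an alkynyl Grignard reagent to a β-hydroxy ketone: the magnesium alkoxide chelates the ketone in a half-chair with the cyclopropyl group equatorial and the slim acetylide attacks axially, cis to the C2 hydrogen, which puts isopropyl equatorial and sets C4.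

Step 11
Reactants: 18 (3R,5S)-5-[(1R,2R,3R)-2-[(4-methoxybenzyl)oxy]-1-methyl-3-(prop-1-en-2-yl)cyclopropyl]-3-(propan-2-yl)pent-1-yne-3,5-diol
Product: 19 (1R,2S,4R,10R)-10-[(4-methoxybenzyl)oxy]dauca-5,8-diene-2,4-diol
Conditions: [Rh(CO)2Cl]2 (5 mol %), ClCH2CH2Cl (0.02 M), 60 °C
Reagents that add atoms: none
Why: Monovalent rhodium, bound to the isopropenyl group, adds oxidatively into the strained cyclopropane bond between the isopropenyl-bearing carbon and the quaternary carbon (the future C9 and C1) to give a σ-alkyl/π-allyl rhodacycle; the tethered alkyne then inserts into the Rh–C(quaternary) bond and C(sp2)–C(sp3) reductive elimination joins the new alkenyl carbon to the far allyl terminus, so that C1–C5 and C6–C7 form in one catalytic turnover. The closest known reaction type is the Rh-catalysed intramolecular [5+2] cycloaddition of vinylcyclopropanes with alkynes, in the variant in which the two-carbon partner is tethered to a cyclopropane carbon cis to the vinyl group. The five-membered ring closes by 5-exo-dig migratory insertion (C1–C5) and the seven-membered ring by reductive elimination from an eight-membered rhodacycle (C6–C7), the C8=C9 double bond coming from the allyl unit. No new stereocentre is created: C1 and C10 are carried over from the cyclopropane (insertion goes with retention at C1), C2 and C4 come from the tether, the stereocentre at the isopropenyl-bearing carbon is destroyed, and C5 is deliberately left trigonal because an alkene partner would be forced by the chelated insertion geometry into a cis ring fusion (5-H syn to the C15 methyl), the opposite of the target. The step needs cleavage of the cyclopropane bond to the quaternary carbon and not of the bond to the PMBO-bearing carbon, and [5+2] and not [3+2] closure: only the rhodacycle from the first cleavage can insert the tethered alkyne in a 5-exo sense (the other should revert), and the cis placement of isopropenyl and side chain, fixed by lactone 8, disfavours reductive elimination at the near allyl terminus, which would put isopropenyl on the concave face of a diquinane. The moderate temperature should keep the thermal homo-1,5-hydrogen shift of the cis-alkenyl cyclopropyl carbinol in check.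

Step 12
Reactants: 19 (1R,2S,4R,10R)-10-[(4-methoxybenzyl)oxy]dauca-5,8-diene-2,4-diol
Product: 20 (1R,2S,4R,10R)-dauca-5,8-diene-2,4,10-triol
Conditions: DDQ (1.3 equiv), CH2Cl2/pH 7 buffer (10:1), 0 °C
Reagents that add atoms: none
Why: Oxidative cleavage of the PMB ether with DDQ (hydride abstraction to the benzylic oxocarbenium ion, then hydrolysis) frees the allylic C10 hydroxyl, so that C2 and C10 can be acetylated together.

Step 13
Reactants: 20 (1R,2S,4R,10R)-dauca-5,8-diene-2,4,10-triol
Product: 21 (1R,2S,4R,10R)-4-hydroxydauca-5,8-diene-2,10-diyl diacetate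
Conditions: Ac2O (3 equiv), pyridine, DMAP (10 mol %), CH2Cl2, 0 °C → rt
Reagents that add atoms: acetic anhydride, CC(=O)OC(C)=O
Why: DMAP-catalysed acylation esterifies the two secondary hydroxyls (C2 and C10), while the hindered tertiary C4 hydroxyl, needed later as a directing group, should not react.

Step 14
Reactants: 21 (1R,2S,4R,10R)-4-hydroxydauca-5,8-diene-2,10-diyl diacetate
Product: 22 (1R,2S,4R,5S,6R,10R)-5,6-epoxy-4-hydroxydauc-8-ene-2,10-diyl diacetate (5β,6β-epoxide)
Conditions: VO(acac)2 (5 mol %), t-BuOOH (1.5 equiv), CH2Cl2, 0 °C → rt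
Reagents that add atoms: tert-butyl hydroperoxide, CC(C)(C)OO
Why: Vanadium-catalysed hydroxyl-directed epoxidation: the tertiary allylic C4 hydroxyl binds the vanadium peroxide and delivers oxygen to the C5=C6 bond on its own (β) face, and the C8=C9 bond, which has no free allylic hydroxyl, is not touched.

Step 15
Reactants: 22 (1R,2S,4R,5S,6R,10R)-5,6-epoxy-4-hydroxydauc-8-ene-2,10-diyl diacetate
Product: 23 (1R,2S,4R,5S,6R,10R)-4,6-dihydroxydauc-8-ene-2,10-diyl diacetate (5α-H, 6β-OH)
Conditions: Cp2TiCl2 (2.5 equiv), Zn dust (6 equiv), THF, rt; then 22, 1,4-cyclohexadiene (10 equiv), rt; aq. NaH2PO4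
Reagents that add atoms: none
Why: Titanocene chloride-mediated reductive epoxide opening (Nugent–RajanBabu): electron transfer from trivalent titanium cleaves the C5–O bond to the tertiary C5 radical, and hydrogen-atom transfer from 1,4-cyclohexadiene should take place on the α face, away from the C15 methyl group and the titanium-bound C6 oxygen on the β face, which sets the trans ring fusion (5α-H) and leaves the 6β alcohol.

Step 16
Reactants: 23 (1R,2S,4R,5S,6R,10R)-4,6-dihydroxydauc-8-ene-2,10-diyl diacetate
Product: 24 (1R,2S,4R,5R,10R)-4-hydroxy-6-oxodauc-8-ene-2,10-diyl diacetate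
Conditions: Dess–Martin periodinane (1.5 equiv), NaHCO3, CH2Cl2, 0 °C → rt
Reagents that add atoms: none
Why: Dess–Martin oxidation of the secondary C6 alcohol (the tertiary C4 hydroxyl is inert) under buffered neutral conditions, which avoid enolisation of the β,γ-unsaturated ketone and so keep C5 and the position of the C8=C9 bond.

Step 17
Reactants: 24 (1R,2S,4R,5R,10R)-4-hydroxy-6-oxodauc-8-ene-2,10-diyl diacetate
Product: 25 (1R,2S,4R,5S,6S,10R)-4,6-dihydroxydauc-8-ene-2,10-diyl diacetate (6α-OH)
Conditions: Me4NBH(OAc)3 (5 equiv), MeCN/AcOH (1:1), −30 °C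
Reagents that add atoms: none
Why: Evans–Saksena reduction: the C4 hydroxyl exchanges an acetate on boron and delivers hydride intramolecularly to the β face of the C6 ketone, giving the 1,3-anti diol, that is the 6α alcohol (C6 set).

Step 18
Reactants: 25 (1R,2S,4R,5S,6S,10R)-4,6-dihydroxydauc-8-ene-2,10-diyl diacetate; 26 3,4-dimethoxybenzoyl chloride
Product: 27 (1R,2S,4R,5S,6S,10R)-2,10-diacetoxy-4-hydroxydauc-8-en-6-yl 3,4-dimethoxybenzoate (CNP0320758.1)
Conditions: 26 (1.5 equiv), Et3N, DMAP, CH2Cl2, rt
Reagents that add atoms: none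
Why: DMAP-catalysed acylation of the only secondary hydroxyl with the aroyl chloride gives the veratrate; the tertiary C4 hydroxyl is too hindered to react.

**Compound list**
1 | 2-methylidenepropane-1,3-diol | C=C(CO)CO | starting material
2 | 4-methoxybenzaldehyde dimethyl acetal | COc1ccc(cc1)C(OC)OC | starting material
3 | 2-(4-methoxyphenyl)-5-methylidene-1,3-dioxane | C=C1COC(c2ccc(OC)cc2)OC1 | intermediate
4 | 2-(4-methoxyphenyl)-5-methyl-4H-1,3-dioxine (racemic at C2) | CC1=COC(c2ccc(OC)cc2)OC1 | intermediate
5 | (Z)-3-[(4-methoxybenzyl)oxy]-2-methylprop-2-en-1-ol | OC/C(C)=C\OCc1ccc(OC)cc1 | intermediate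
6 | glyoxylic acid chloride p-toluenesulfonylhydrazone | O=C(Cl)/C=N/NS(=O)(=O)c1ccc(C)cc1 | starting material
7 | (Z)-3-[(4-methoxybenzyl)oxy]-2-methylprop-2-en-1-yl 2-diazoacetate | [N-]=[N+]=CC(=O)OC/C(C)=C\OCc1ccc(OC)cc1 | intermediate
8 | (1R,5R,6R)-6-[(4-methoxybenzyl)oxy]-5-methyl-3-oxabicyclo[3.1.0]hexan-2-one (PMBO endo) | O=C1OC[C@]2(C)[C@H](OCc3ccc(OC)cc3)[C@H]12 | intermediate
9 | 1-[(1R,2R,3R)-3-(hydroxymethyl)-2-[(4-methoxybenzyl)oxy]-3-methylcyclopropyl]ethan-1-one (acetyl, PMBO and CH2OH all cis; in equilibrium with its hemiketal) | CC(=O)[C@H]1[C@@H](OCc2ccc(OC)cc2)[C@@]1(C)CO | intermediate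
10 | [(1R,2R,3R)-2-[(4-methoxybenzyl)oxy]-1-methyl-3-(prop-1-en-2-yl)cyclopropyl]methanol (isopropenyl, PMBO and CH2OH all cis) | C=C(C)[C@H]1[C@@H](OCc2ccc(OC)cc2)[C@@]1(C)CO | intermediate
11 | (1S,2R,3R)-2-[(4-methoxybenzyl)oxy]-1-methyl-3-(prop-1-en-2-yl)cyclopropane-1-carbaldehyde | C=C(C)[C@H]1[C@@H](OCc2ccc(OC)cc2)[C@@]1(C)C=O | intermediate
12 | 3-methylbutan-2-one | CC(C)C(C)=O | starting material
13 | dicyclohexyl[(3-methylbut-1-en-2-yl)oxy]borane (boron enolate of 12) | C=C(OB(C1CCCCC1)C1CCCCC1)C(C)C | intermediate (not isolated)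
14 | dicyclohexylboron aldolate of 15 | C=C(C)[C@H]1[C@@H](OCc2ccc(OC)cc2)[C@@]1(C)[C@@H](OB(C2CCCCC2)C2CCCCC2)CC(=O)C(C)C | intermediate (not isolated)
15 | (1S)-1-hydroxy-1-[(1R,2R,3R)-2-[(4-methoxybenzyl)oxy]-1-methyl-3-(prop-1-en-2-yl)cyclopropyl]-4-methylpentan-3-one | C=C(C)[C@H]1[C@@H](OCc2ccc(OC)cc2)[C@@]1(C)[C@@H](O)CC(=O)C(C)C | intermediate
16 | ethynylmagnesium bromide | C#C[Mg]Br | starting material
17 | bromomagnesium alkoxide of 15 | C=C(C)[C@H]1[C@@H](OCc2ccc(OC)cc2)[C@@]1(C)[C@@H](O[Mg]Br)CC(=O)C(C)C | intermediate (not isolated)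
18 | (3R,5S)-5-[(1R,2R,3R)-2-[(4-methoxybenzyl)oxy]-1-methyl-3-(prop-1-en-2-yl)cyclopropyl]-3-(propan-2-yl)pent-1-yne-3,5-diol | C=C(C)[C@H]1[C@@H](OCc2ccc(OC)cc2)[C@@]1(C)[C@@H](O)C[C@@](O)(C(C)C)C#C | intermediate
19 | (1R,2S,4R,10R)-10-[(4-methoxybenzyl)oxy]dauca-5,8-diene-2,4-diol (2α-OH, 4β-OH, 10α-OPMB) | C1C(C)=C[C@@H](OCc2ccc(OC)cc2)[C@@]3(C)[C@@H](O)C[C@@](O)(C(C)C)C3=C1 | intermediate
20 | (1R,2S,4R,10R)-dauca-5,8-diene-2,4,10-triol | C1C(C)=C[C@@H](O)[C@@]2(C)[C@@H](O)C[C@@](O)(C(C)C)C2=C1 | intermediate
21 | (1R,2S,4R,10R)-4-hydroxydauca-5,8-diene-2,10-diyl diacetate | C1C(C)=C[C@@H](OC(C)=O)[C@@]2(C)[C@@H](OC(C)=O)C[C@@](O)(C(C)C)C2=C1 | intermediate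
22 | (1R,2S,4R,5S,6R,10R)-5,6-epoxy-4-hydroxydauc-8-ene-2,10-diyl diacetate (5β,6β-epoxide) | O1[C@@H]2CC(C)=C[C@@H](OC(C)=O)[C@@]3(C)[C@@H](OC(C)=O)C[C@@](O)(C(C)C)[C@@]123 | intermediate
23 | (1R,2S,4R,5S,6R,10R)-4,6-dihydroxydauc-8-ene-2,10-diyl diacetate (5α-H, 6β-OH) | O[C@@H]1CC(C)=C[C@@H](OC(C)=O)[C@@]2(C)[C@@H](OC(C)=O)C[C@@](O)(C(C)C)[C@H]12 | intermediate
24 | (1R,2S,4R,5R,10R)-4-hydroxy-6-oxodauc-8-ene-2,10-diyl diacetate | O=C1CC(C)=C[C@@H](OC(C)=O)[C@@]2(C)[C@@H](OC(C)=O)C[C@@](O)(C(C)C)[C@H]12 | intermediate
25 | (1R,2S,4R,5S,6S,10R)-4,6-dihydroxydauc-8-ene-2,10-diyl diacetate (6α-OH) | O[C@H]1CC(C)=C[C@@H](OC(C)=O)[C@@]2(C)[C@@H](OC(C)=O)C[C@@](O)(C(C)C)[C@H]12 | intermediate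
26 | 3,4-dimethoxybenzoyl chloride | COc1ccc(C(=O)Cl)cc1OC | starting material
27 | (1R,2S,4R,5S,6S,10R)-2,10-diacetoxy-4-hydroxydauc-8-en-6-yl 3,4-dimethoxybenzoate (CNP0320758.1) | COc1ccc(C(=O)O[C@H]2CC(C)=C[C@@H](OC(C)=O)[C@@]3(C)[C@@H](OC(C)=O)C[C@@](O)(C(C)C)[C@H]23)cc1OC | target

**Step count**
Total: 18 steps. Longest linear sequence: 18 steps (the route is linear from 1).

**Steps most likely to fail**

Step 11. What may go wrong: insertion of rhodium into the other cyclopropane bond (toward the PMBO-bearing carbon), alkyne insertion so slow that the thermal homo-1,5-hydrogen shift of the cis-alkenyl cyclopropyl carbinol takes over, or reductive elimination at the near allyl terminus ([3+2] closure). Fallback: the cycloaddition is run on an electron-poor ynone and the isopropyl group is added afterwards. It sets out from 11 and comes back at 19. Aldehyde 11 is combined with the dicyclohexylboron enolate of 4-(trimethylsilyl)but-3-yn-2-one (same boron aldol and same facial preference as step 9) to give the β-hydroxy silyl ynone F1. Treatment with [Rh(CO)2Cl]2 at room temperature, where ynones insert fast and thermal side reactions are slow, should give the C6-silyl dienone F2. Addition of i-PrMgCl/CeCl3 to the C4 ketone, expected anti to the C15 methyl group, gives the silyl diene diol F3. n-Bu4NF in THF then removes the C6 silyl group by 1,4-migration from carbon to the cis C4 alkoxide (Brook rearrangement) and protonation, which gives 19.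

Step 15. What may go wrong: hydrogen-atom transfer to the β face of the C5 radical (cis ring fusion), or capture of the radical by a second titanium centre with loss of the C6 hydrogen. Fallback: hydroboration–oxidation in place of the epoxide sequence. It sets out from 21 and comes back at 25. BH3·SMe2 in THF at 0 °C should add hydrogen to C5 and boron to C6 in a syn fashion from the α face, anti to the C15 methyl group as with Δ5-steroids, the C4 borate ester adding to the shielding of the β face. Oxidation with NaBO3 (retention) then gives 25 directly, so that 22 to 24 are bypassed. The C8=C9 bond may compete, so the borane is used in slight excess only. No new compound is made (F0).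

Step 9. What may go wrong: addition to the other face of the aldehyde (from the isopropenyl side), which would give the C2 epimer and, through the chelate of step 10, the wrong C4 as well. Fallback: a reagent-controlled acetate aldol with a chiral ester. It sets out from 11 and comes back at 15. The dianion of (S)-2-hydroxy-1,2,2-triphenylethyl acetate (LiN(i-Pr)2, 2 equiv, THF, −78 °C, then MgBr2) adds to 11 to give the triphenylglycol ester F4, in which the ester group should control the aldehyde face (S carbinol). MeNH(OMe)·HCl/i-PrMgCl converts it into the N-methoxy-N-methylamide F5, and i-PrMgCl (excess) then gives 15.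

Further compounds
F1 | step 11 | (5S)-5-hydroxy-5-[(1R,2R,3R)-2-[(4-methoxybenzyl)oxy]-1-methyl-3-(prop-1-en-2-yl)cyclopropyl]-1-(trimethylsilyl)pent-1-yn-3-one | C=C(C)[C@H]1[C@@H](OCc2ccc(OC)cc2)[C@@]1(C)[C@@H](O)CC(=O)C#C[Si](C)(C)C
F2 | step 11 | 2α-hydroxy-10α-[(4-methoxybenzyl)oxy]-6-(trimethylsilyl)-11,12,13-trinordauca-5,8-dien-4-one (C4 ketone, no isopropyl) | C1C(C)=C[C@@H](OCc2ccc(OC)cc2)[C@@]3(C)[C@@H](O)CC(=O)C3=C1[Si](C)(C)C
F3 | step 11 | 10α-[(4-methoxybenzyl)oxy]-6-(trimethylsilyl)dauca-5,8-diene-2α,4β-diol | C1C(C)=C[C@@H](OCc2ccc(OC)cc2)[C@@]3(C)[C@@H](O)C[C@@](O)(C(C)C)C3=C1[Si](C)(C)C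
F0 | step 15 | none | none
F4 | step 9 | (S)-2-hydroxy-1,2,2-triphenylethyl (3S)-3-hydroxy-3-[(1R,2R,3R)-2-[(4-methoxybenzyl)oxy]-1-methyl-3-(prop-1-en-2-yl)cyclopropyl]propanoate | C=C(C)[C@H]1[C@@H](OCc2ccc(OC)cc2)[C@@]1(C)[C@@H](O)CC(=O)O[C@@H](c1ccccc1)C(O)(c1ccccc1)c1ccccc1
F5 | step 9 | (3S)-3-hydroxy-N-methoxy-3-[(1R,2R,3R)-2-[(4-methoxybenzyl)oxy]-1-methyl-3-(prop-1-en-2-yl)cyclopropyl]-N-methylpropanamide | C=C(C)[C@H]1[C@@H](OCc2ccc(OC)cc2)[C@@]1(C)[C@@H](O)CC(=O)N(C)OC
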